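**Plan**

- Retrosynthesis: after the silyl ether, the two benzyl groups and the C2 O-methyl group are removed, ring A is cut at C1–C2, C2–C3, C4–C5 and C5–C6. Ring A (C1 ester carbon, C2 OMe, C3 CH2OH, C4 OMe, C5 H, C6 CH3) is a resorcinol diether whose oxygens at C2 and C4 flank the carbon branch at C3, which is the pattern a vinylketene and a 1-alkoxyalkyne assemble.
- These cuts leave a diazo ketone that already carries ring B as a simple enoate ester, and a silyloxymethyl ynol ether. The diazo ketone is cut further at the aryl ester C–O bond and at its C=C bond.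
- Forward: ring B phenol from methyl atrarate (steps 1–4); enone acid by Wittig reaction (steps 5–6); esterification and diazo transfer (steps 7–8); ynol ether from trichloroethylene (steps 9–10); benzannulation builds ring A on the ring B ester (step 11); O-methylation, debenzylation and desilylation (steps 12–14).
- Stereochemistry: the target has no stereocentre. The E enoate geometry set in the Wittig step only steers the benzannulation and disappears on aromatization.

Key step: step 11

Assumption: ring A is numbered C1 (carbon bearing the ester carbonyl) to C6 (methyl-bearing carbon), and ring B carries primed numbers starting at the carboxyl-bearing carbon C1'.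

**Route**

Step 1
Reactants: 1 methyl 2,4-dihydroxy-3,6-dimethylbenzoate
Product: 2 methyl 2-hydroxy-3,6-dimethyl-4-(prop-2-en-1-yloxy)benzoate
Conditions: allyl bromide (1.05 equiv), K2CO3, acetone, reflux
Reagents that add atoms: allyl bromide, C=CCBr
Why: The 2-hydroxyl is tied up in a hydrogen bond to the ester carbonyl, so Williamson etherification with one equivalent of allyl bromide should take place only at the free, more acidic 4-hydroxyl.

Step 2
Reactants: 2 methyl 2-hydroxy-3,6-dimethyl-4-(prop-2-en-1-yloxy)benzoate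
Product: 3 2-hydroxy-3,6-dimethyl-4-(prop-2-en-1-yloxy)benzoic acid
Conditions: KOH (aq, 4 M), EtOH, reflux; then HCl (aq), 0 °C
Reagents that add atoms: potassium hydroxide, [K+].[OH-]
Why: Saponification of the salicylate-type ester is assisted by the ortho phenoxide, the allyl ether is inert to aqueous base, and cold acidification should avoid decarboxylation of the resorcylic acid.

Step 3
Reactants: 3 2-hydroxy-3,6-dimethyl-4-(prop-2-en-1-yloxy)benzoic acid
Product: 5 benzyl 2-(benzyloxy)-3,6-dimethyl-4-(prop-2-en-1-yloxy)benzoate, via phenolic benzyl ester 4 (not isolated)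
Conditions: BnBr (2.5 equiv), K2CO3 (3 equiv), DMF, 60 °C
Reagents that add atoms: benzyl bromide, BrCc1ccccc1
Why: Carbonate-mediated alkylation benzylates the carboxylate first (giving 4), and the chelated phenol then undergoes Williamson etherification with the excess of benzyl bromide in warm DMF.

Step 4
Reactants: 5 benzyl 2-(benzyloxy)-3,6-dimethyl-4-(prop-2-en-1-yloxy)benzoate
Product: 6 benzyl 2-(benzyloxy)-4-hydroxy-3,6-dimethylbenzoate
Conditions: Pd(PPh3)4 (3 mol %), morpholine (5 equiv), THF, rt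
Reagents that add atoms: none
Why: In this Tsuji–Trost deallylation zerovalent palladium ionizes the aryl allyl ether to a π-allyl complex that morpholine captures, while the benzyl ether and benzyl ester are not touched.

Step 5
Reactants: 7 butane-2,3-dione (3 equiv); 8 tert-butyl (triphenyl-λ5-phosphanylidene)acetate
Product: 9 tert-butyl (2E)-3-methyl-4-oxopent-2-enoate
Conditions: CH2Cl2, 0 °C → rt
Reagents that add atoms: none
Why: Wittig olefination of one carbonyl of the activated 1,2-diketone by the stabilized ylide is expected to place the ester trans to the acetyl group (E), and the excess of diketone suppresses double olefination.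

Step 6
Reactants: 9 tert-butyl (2E)-3-methyl-4-oxopent-2-enoate
Product: 10 (2E)-3-methyl-4-oxopent-2-enoic acid
Conditions: CF3CO2H/CH2Cl2 (1:4), 0 °C → rt
Reagents that add atoms: none
Why: Acidolysis of the tert-butyl ester proceeds by loss of isobutene, and the E acid cannot close to a cyclic pseudo-acid, so the alkene geometry should be retained.

Step 7
Reactants: 6 benzyl 2-(benzyloxy)-4-hydroxy-3,6-dimethylbenzoate; 10 (2E)-3-methyl-4-oxopent-2-enoic acid
Product: 11 benzyl 2-(benzyloxy)-3,6-dimethyl-4-{[(2E)-3-methyl-4-oxopent-2-enoyl]oxy}benzoate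
Conditions: DCC (1.1 equiv), DMAP (0.1 equiv), CH2Cl2, 0 °C → rt
Reagents that add atoms: none
Why: Steglich esterification (carbodiimide activation with DMAP as acyl-transfer catalyst) should acylate the only free hydroxyl of 6 with an unhindered enoic acid, so the crowded depside ester of the target is made before ring A exists.

Step 8
Reactants: 11 benzyl 2-(benzyloxy)-3,6-dimethyl-4-{[(2E)-3-methyl-4-oxopent-2-enoyl]oxy}benzoate
Product: 14 benzyl 2-(benzyloxy)-4-{[(2E)-5-diazo-3-methyl-4-oxopent-2-enoyl]oxy}-3,6-dimethylbenzoate, via lithium dienolate 12 (not isolated), via trifluoroacetyl diketone 13 (not isolated)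
Conditions: LiN(SiMe3)2 (1.1 equiv), THF, −78 °C; CF3CO2CH2CF3 (1.2 equiv), −78 °C; 5% aq HCl work-up; then MsN3 (1.5 equiv), Et3N (1.5 equiv), H2O (1 equiv), MeCN, rt
Reagents that add atoms: methanesulfonyl azide, CS(=O)(=O)N=[N+]=[N-]
Why: In this detrifluoroacetylative (deacylative Regitz-type) diazo transfer the kinetic enolate 12 is C-acylated to the activated 1,3-diketone 13, which takes up the diazo group from the sulfonyl azide and loses the trifluoroacetyl group, so the electron-poor alkene never meets diazomethane.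

Step 9
Reactants: 15 trichloroethene
Product: 17 (E)-1,2-dichloro-1-methoxyethene, via dichloroethyne 16 (not isolated)
Conditions: KH (2 equiv), MeOH (1 equiv), THF, 0 °C; then 15 (1.1 equiv), −50 °C → rt; fractional distillation
Reagents that add atoms: methanol, CO
Why: Potassium methoxide dehydrochlorinates trichloroethene to dichloroethyne 16 (β-elimination), and methanol then adds to it in anti fashion (nucleophilic addition to a haloalkyne) to give the E dichlorovinyl ether.

Step 10
Reactants: 17 (E)-1,2-dichloro-1-methoxyethene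
Product: 21 [(3-methoxyprop-2-yn-1-yl)oxy]tri(propan-2-yl)silane, via 1-chloro-2-methoxyethyne 18 (not isolated), via (methoxyethynyl)lithium 19 (not isolated), via lithium 3-methoxyprop-2-yn-1-olate 20 (not isolated)
Conditions: n-BuLi (2.1 equiv), THF, −78 → −40 °C; (CH2O)n (1.05 equiv), −40 °C → rt; TIPSCl (1.1 equiv), 0 °C → rt
Reagents that add atoms: formaldehyde (as paraformaldehyde), C=O; chlorotri(propan-2-yl)silane, CC(C)[Si](Cl)(C(C)C)C(C)C
Why: n-BuLi effects dehydrochlorination to 18 and chlorine–lithium exchange to the acetylide 19, which adds to formaldehyde (acetylide 1,2-addition), and the alkoxide 20 is O-silylated in the same flask so that the acid-sensitive ynol ether alcohol is never isolated.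

Step 11
Reactants: 14 benzyl 2-(benzyloxy)-4-{[(2E)-5-diazo-3-methyl-4-oxopent-2-enoyl]oxy}-3,6-dimethylbenzoate; 21 [(3-methoxyprop-2-yn-1-yl)oxy]tri(propan-2-yl)silane (1.2 equiv)
Product: 26 benzyl 2-(benzyloxy)-4-{[2-hydroxy-4-methoxy-6-methyl-3-({[tri(propan-2-yl)silyl]oxy}methyl)benzoyl]oxy}-3,6-dimethylbenzoate, via vinylketene 22 (not isolated), via cyclobutenone 23 (not isolated), via dienylketene 24 (not isolated), via cyclohexadienone 25 (not isolated)
Conditions: hν (medium-pressure mercury lamp, borosilicate filter, >300 nm), CH2Cl2, rt; then toluene, 80–110 °C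
Reagents that add atoms: none
Why: Irradiation expels nitrogen from 14 with 1,2-shift of the alkenyl carbon to the former diazo carbon (photochemical Wolff rearrangement, forming C5–C6) and gives the ester-substituted vinylketene 22. The ynol ether 21 adds to the ketene in a regiospecific (2+2) cycloaddition to cyclobutenone 23: its carbon β to methoxy bonds to the ketene carbonyl carbon (C2–C3) and its methoxy-bearing carbon to the former diazo carbon (C4–C5). On warming, 23 opens by four-electron electrocyclic cleavage to dienylketene 24, and ring A then closes by a thermal disrotatory 6π electrocyclization (C1–C2) to dienone 25, which tautomerizes to phenol 26. The closest known reaction is the Danheiser benzannulation in its second-generation diazo ketone form with 1-alkoxyalkynes. No stereocentre is created in the product, since the sp3 centres of 23 and 25 are erased on aromatization. The step needs regioselectivity, which the polarization of the ynol ether secures by placing the silyloxymethyl carbon between the two oxygens, and it needs the E enoate, which keeps the ester carbonyl away from the ketene and puts hydrogen rather than the ester on the inside of the closing triene.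

Step 12
Reactants: 26 benzyl 2-(benzyloxy)-4-{[2-hydroxy-4-methoxy-6-methyl-3-({[tri(propan-2-yl)silyl]oxy}methyl)benzoyl]oxy}-3,6-dimethylbenzoate
Product: 27 benzyl 2-(benzyloxy)-4-{[2,4-dimethoxy-6-methyl-3-({[tri(propan-2-yl)silyl]oxy}methyl)benzoyl]oxy}-3,6-dimethylbenzoate
Conditions: MeI (3 equiv), K2CO3 (2 equiv), DMF, rt → 40 °C
Reagents that add atoms: iodomethane, CI
Why: Williamson O-methylation of the only free phenol should proceed cleanly because silyl migration to the phenoxide would generate a far more basic alkoxide, and the di-ortho-substituted aryl ester is shielded from carbonate.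

Step 13
Reactants: 27 benzyl 2-(benzyloxy)-4-{[2,4-dimethoxy-6-methyl-3-({[tri(propan-2-yl)silyl]oxy}methyl)benzoyl]oxy}-3,6-dimethylbenzoate
Product: 28 4-{[2,4-dimethoxy-6-methyl-3-({[tri(propan-2-yl)silyl]oxy}methyl)benzoyl]oxy}-2-hydroxy-3,6-dimethylbenzoic acid
Conditions: H2 (1 atm), 10% Pd/C, EtOAc, rt
Reagents that add atoms: none
Why: Catalytic hydrogenolysis cleaves the benzyl ester and the aryl benzyl ether, whereas the benzylic C–O bond of ring A carries a bulky, poorly leaving silyloxy group and should persist in a neutral aprotic solvent.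

Step 14
Reactants: 28 4-{[2,4-dimethoxy-6-methyl-3-({[tri(propan-2-yl)silyl]oxy}methyl)benzoyl]oxy}-2-hydroxy-3,6-dimethylbenzoic acid
Product: 29 2-hydroxy-4-{[3-(hydroxymethyl)-2,4-dimethoxy-6-methylbenzoyl]oxy}-3,6-dimethylbenzoic acid
Conditions: Bu4NF (3 equiv), AcOH (3 equiv), THF, 0 °C → rt
Reagents that add atoms: none
Why: Fluoride-induced desilylation releases the primary alcohol, and the acetic acid buffer keeps the medium near neutral so that the hindered depside ester and the acid-labile 2,6-dimethoxybenzyl alcohol should survive.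

**Compound list**

1 | methyl 2,4-dihydroxy-3,6-dimethylbenzoate (methyl atrarate) | COC(=O)c1c(C)cc(O)c(C)c1O | starting material
2 | methyl 2-hydroxy-3,6-dimethyl-4-(prop-2-en-1-yloxy)benzoate | COC(=O)c1c(C)cc(OCC=C)c(C)c1O | intermediate
3 | 2-hydroxy-3,6-dimethyl-4-(prop-2-en-1-yloxy)benzoic acid | OC(=O)c1c(C)cc(OCC=C)c(C)c1O | intermediate
4 | benzyl 2-hydroxy-3,6-dimethyl-4-(prop-2-en-1-yloxy)benzoate | O=C(OCc1ccccc1)c1c(C)cc(OCC=C)c(C)c1O | intermediate
5 | benzyl 2-(benzyloxy)-3,6-dimethyl-4-(prop-2-en-1-yloxy)benzoate | O=C(OCc1ccccc1)c1c(C)cc(OCC=C)c(C)c1OCc1ccccc1 | intermediate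
6 | benzyl 2-(benzyloxy)-4-hydroxy-3,6-dimethylbenzoate | O=C(OCc1ccccc1)c1c(C)cc(O)c(C)c1OCc1ccccc1 | intermediate
7 | butane-2,3-dione | CC(=O)C(C)=O | starting material
8 | tert-butyl (triphenyl-λ5-phosphanylidene)acetate | CC(C)(C)OC(=O)C=P(c1ccccc1)(c1ccccc1)c1ccccc1 | starting material
9 | tert-butyl (2E)-3-methyl-4-oxopent-2-enoate | CC(=O)/C(C)=C/C(=O)OC(C)(C)C | intermediate
10 | (2E)-3-methyl-4-oxopent-2-enoic acid | CC(=O)/C(C)=C/C(=O)O | intermediate
11 | benzyl 2-(benzyloxy)-3,6-dimethyl-4-{[(2E)-3-methyl-4-oxopent-2-enoyl]oxy}benzoate | CC(=O)/C(C)=C/C(=O)Oc1cc(C)c(C(=O)OCc2ccccc2)c(OCc2ccccc2)c1C | intermediate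
12 | lithium (3E)-5-{3-(benzyloxy)-4-[(benzyloxy)carbonyl]-2,5-dimethylphenoxy}-3-methyl-5-oxopenta-1,3-dien-2-olate (kinetic enolate of 11) | C=C(O[Li])/C(C)=C/C(=O)Oc1cc(C)c(C(=O)OCc2ccccc2)c(OCc2ccccc2)c1C | intermediate
13 | benzyl 2-(benzyloxy)-3,6-dimethyl-4-{[(2E)-7,7,7-trifluoro-3-methyl-4,6-dioxohept-2-enoyl]oxy}benzoate | O=C(CC(=O)/C(C)=C/C(=O)Oc1cc(C)c(C(=O)OCc2ccccc2)c(OCc2ccccc2)c1C)C(F)(F)F | intermediate
14 | benzyl 2-(benzyloxy)-4-{[(2E)-5-diazo-3-methyl-4-oxopent-2-enoyl]oxy}-3,6-dimethylbenzoate | [N-]=[N+]=CC(=O)/C(C)=C/C(=O)Oc1cc(C)c(C(=O)OCc2ccccc2)c(OCc2ccccc2)c1C | intermediate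
15 | trichloroethene | ClC=C(Cl)Cl | starting material
16 | dichloroethyne | ClC#CCl | intermediate
17 | (E)-1,2-dichloro-1-methoxyethene | CO/C(Cl)=C\Cl | intermediate
18 | 1-chloro-2-methoxyethyne | COC#CCl | intermediate
19 | (methoxyethynyl)lithium | COC#C[Li] | intermediate
20 | lithium 3-methoxyprop-2-yn-1-olate | COC#CCO[Li] | intermediate
21 | [(3-methoxyprop-2-yn-1-yl)oxy]tri(propan-2-yl)silane | COC#CCO[Si](C(C)C)(C(C)C)C(C)C | intermediate
22 | benzyl 2-(benzyloxy)-3,6-dimethyl-4-{[(2E)-3-methyl-5-oxopenta-2,4-dienoyl]oxy}benzoate (vinylketene) | O=C=C/C(C)=C/C(=O)Oc1cc(C)c(C(=O)OCc2ccccc2)c(OCc2ccccc2)c1C | intermediate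
23 | benzyl 2-(benzyloxy)-4-{[(2E)-3-(2-methoxy-4-oxo-3-{[tri(propan-2-yl)silyl]oxymethyl}cyclobut-2-en-1-yl)but-2-enoyl]oxy}-3,6-dimethylbenzoate (racemic cyclobutenone) | COC1=C(CO[Si](C(C)C)(C(C)C)C(C)C)C(=O)C1/C(C)=C/C(=O)Oc1cc(C)c(C(=O)OCc2ccccc2)c(OCc2ccccc2)c1C | intermediate
24 | benzyl 2-(benzyloxy)-4-{[(2E,4E)-5-methoxy-3-methyl-7-oxo-6-{[tri(propan-2-yl)silyl]oxymethyl}hepta-2,4,6-trienoyl]oxy}-3,6-dimethylbenzoate (dienylketene) | O=C=C(CO[Si](C(C)C)(C(C)C)C(C)C)/C(OC)=C\C(C)=C\C(=O)Oc1cc(C)c(C(=O)OCc2ccccc2)c(OCc2ccccc2)c1C | intermediate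
25 | benzyl 2-(benzyloxy)-4-{[4-methoxy-6-methyl-2-oxo-3-{[tri(propan-2-yl)silyl]oxymethyl}cyclohexa-3,5-diene-1-carbonyl]oxy}-3,6-dimethylbenzoate (racemic dienone) | COC1=C(CO[Si](C(C)C)(C(C)C)C(C)C)C(=O)C(C(=O)Oc2cc(C)c(C(=O)OCc3ccccc3)c(OCc3ccccc3)c2C)C(C)=C1 | intermediate
26 | benzyl 2-(benzyloxy)-4-{[2-hydroxy-4-methoxy-6-methyl-3-({[tri(propan-2-yl)silyl]oxy}methyl)benzoyl]oxy}-3,6-dimethylbenzoate | COc1cc(C)c(C(=O)Oc2cc(C)c(C(=O)OCc3ccccc3)c(OCc3ccccc3)c2C)c(O)c1CO[Si](C(C)C)(C(C)C)C(C)C | intermediate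
27 | benzyl 2-(benzyloxy)-4-{[2,4-dimethoxy-6-methyl-3-({[tri(propan-2-yl)silyl]oxy}methyl)benzoyl]oxy}-3,6-dimethylbenzoate | COc1cc(C)c(C(=O)Oc2cc(C)c(C(=O)OCc3ccccc3)c(OCc3ccccc3)c2C)c(OC)c1CO[Si](C(C)C)(C(C)C)C(C)C | intermediate
28 | 4-{[2,4-dimethoxy-6-methyl-3-({[tri(propan-2-yl)silyl]oxy}methyl)benzoyl]oxy}-2-hydroxy-3,6-dimethylbenzoic acid | COc1cc(C)c(C(=O)Oc2cc(C)c(C(=O)O)c(O)c2C)c(OC)c1CO[Si](C(C)C)(C(C)C)C(C)C | intermediate
29 | 2-hydroxy-4-{[3-(hydroxymethyl)-2,4-dimethoxy-6-methylbenzoyl]oxy}-3,6-dimethylbenzoic acid (CNP0372912.0) | COc1cc(C)c(C(=O)Oc2cc(C)c(C(=O)O)c(O)c2C)c(OC)c1CO | target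

**Totals**

Total step count: 14.
Longest linear sequence: 10 steps (steps 1–4, 7, 8, 11–14, from methyl atrarate). The enone acid (steps 5–6) and the ynol ether (steps 9–10) are convergent branches.

**Steps most likely to fail**

1. Step 11 (benzannulation). The enoate may photoisomerize to the Z form before nitrogen is lost, and the Z vinylketene can be diverted into an α-pyrone by closure onto its own ester carbonyl. The ketene may also dimerize or be trapped before the alkyne captures it, and the final 6π closure of the ester-substituted triene may be slow.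
 Fallback: it sets out from phenol 6 and comes back at 27. Ring A is made by classical arene chemistry and the depside bond by acylation. 3,5-Dimethoxytoluene is lithiated between its methoxy groups (n-BuLi, N,N,N',N'-tetramethylethylenediamine, Et2O) to (2,6-dimethoxy-4-methylphenyl)lithium F1 and formylated with DMF to 2,6-dimethoxy-4-methylbenzaldehyde F2. Reduction with NaBH4 gives (2,6-dimethoxy-4-methylphenyl)methanol F3, and silylation (TIPSCl, imidazole) gives [(2,6-dimethoxy-4-methylphenyl)methoxy]tri(propan-2-yl)silane F4. N-Bromosuccinimide in MeCN brominates one of the two equivalent free ring positions to [(3-bromo-2,6-dimethoxy-4-methylphenyl)methoxy]tri(propan-2-yl)silane F5. Bromine–lithium exchange (n-BuLi, −78 °C) gives {2,4-dimethoxy-6-methyl-3-[({tri(propan-2-yl)silyl}oxy)methyl]phenyl}lithium F6, and carboxylation with CO2 gives 2,4-dimethoxy-6-methyl-3-({[tri(propan-2-yl)silyl]oxy}methyl)benzoic acid F7. 1-Chloro-N,N,2-trimethylprop-1-en-1-amine converts the acid under neutral conditions into 2,4-dimethoxy-6-methyl-3-({[tri(propan-2-yl)silyl]oxy}methyl)benzoyl chloride F8, which acylates 6 (Et3N, DMAP, toluene, 60 °C) to give 27.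

2. Step 8 (diazo transfer). The lithium dienolate may condense with the aryl ester or the enoate of a second molecule before it is trifluoroacetylated. The activated diketone may also cyclize onto the enoate, or the aryl ester may be cleaved by the amine and water during the transfer.
 Fallback: it sets out from phenol 6 and comes back at 14, bypassing 11. Phenol 6 opens citraconic anhydride (Et3N, DMAP cat., CH2Cl2), expected mainly at the carbonyl remote from the methyl group, to give benzyl 2-(benzyloxy)-4-{[(2Z)-3-carboxybut-2-enoyl]oxy}-3,6-dimethylbenzoate F9. Iodine-catalysed isomerization under visible light gives the mesaconate half ester benzyl 2-(benzyloxy)-4-{[(2E)-3-carboxybut-2-enoyl]oxy}-3,6-dimethylbenzoate F10. Oxalyl chloride with catalytic DMF gives benzyl 2-(benzyloxy)-4-{[(2E)-3-(carbonochloridoyl)but-2-enoyl]oxy}-3,6-dimethylbenzoate F11. Acylation of Me3SiCHN2 (MeCN, 0 °C), a bulkier and less dipolarophile-prone reagent than diazomethane, then delivers 14.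

3. Step 2 (saponification). Acyl substitution at the ester flanked by the phenoxide and the 6-methyl group may be slow, and the resorcylic acid may decarboxylate during prolonged heating or acidification.
 Fallback: it sets out from 2 and comes back at 5, replacing attack at the carbonyl by attack at the ester methyl group. The phenol of 2 is benzylated first (BnBr, K2CO3, DMF, 60 °C) to methyl 2-(benzyloxy)-3,6-dimethyl-4-(prop-2-en-1-yloxy)benzoate F12. The methyl ester is then cleaved by SN2 dealkylation with LiSPr in hexamethylphosphoramide at rt to 2-(benzyloxy)-3,6-dimethyl-4-(prop-2-en-1-yloxy)benzoic acid F13. The carboxylate is benzylated (BnBr, KHCO3, DMF) to give 5.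

**Further compounds**

F1 | step 11 | (2,6-dimethoxy-4-methylphenyl)lithium | [Li]c1c(OC)cc(C)cc1OC
F2 | step 11 | 2,6-dimethoxy-4-methylbenzaldehyde | COc1cc(C)cc(OC)c1C=O
F3 | step 11 | (2,6-dimethoxy-4-methylphenyl)methanol | COc1cc(C)cc(OC)c1CO
F4 | step 11 | [(2,6-dimethoxy-4-methylphenyl)methoxy]tri(propan-2-yl)silane | COc1cc(C)cc(OC)c1CO[Si](C(C)C)(C(C)C)C(C)C
F5 | step 11 | [(3-bromo-2,6-dimethoxy-4-methylphenyl)methoxy]tri(propan-2-yl)silane | COc1cc(C)c(Br)c(OC)c1CO[Si](C(C)C)(C(C)C)C(C)C
F6 | step 11 | {2,4-dimethoxy-6-methyl-3-[({tri(propan-2-yl)silyl}oxy)methyl]phenyl}lithium | COc1cc(C)c([Li])c(OC)c1CO[Si](C(C)C)(C(C)C)C(C)C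
F7 | step 11 | 2,4-dimethoxy-6-methyl-3-({[tri(propan-2-yl)silyl]oxy}methyl)benzoic acid | COc1cc(C)c(C(=O)O)c(OC)c1CO[Si](C(C)C)(C(C)C)C(C)C
F8 | step 11 | 2,4-dimethoxy-6-methyl-3-({[tri(propan-2-yl)silyl]oxy}methyl)benzoyl chloride | COc1cc(C)c(C(Cl)=O)c(OC)c1CO[Si](C(C)C)(C(C)C)C(C)C
F9 | step 8 | benzyl 2-(benzyloxy)-4-{[(2Z)-3-carboxybut-2-enoyl]oxy}-3,6-dimethylbenzoate | OC(=O)/C(C)=C\C(=O)Oc1cc(C)c(C(=O)OCc2ccccc2)c(OCc2ccccc2)c1C
F10 | step 8 | benzyl 2-(benzyloxy)-4-{[(2E)-3-carboxybut-2-enoyl]oxy}-3,6-dimethylbenzoate | OC(=O)/C(C)=C/C(=O)Oc1cc(C)c(C(=O)OCc2ccccc2)c(OCc2ccccc2)c1C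
F11 | step 8 | benzyl 2-(benzyloxy)-4-{[(2E)-3-(carbonochloridoyl)but-2-enoyl]oxy}-3,6-dimethylbenzoate | O=C(Cl)/C(C)=C/C(=O)Oc1cc(C)c(C(=O)OCc2ccccc2)c(OCc2ccccc2)c1C
F12 | step 2 | methyl 2-(benzyloxy)-3,6-dimethyl-4-(prop-2-en-1-yloxy)benzoate | COC(=O)c1c(C)cc(OCC=C)c(C)c1OCc1ccccc1
F13 | step 2 | 2-(benzyloxy)-3,6-dimethyl-4-(prop-2-en-1-yloxy)benzoic acid | OC(=O)c1c(C)cc(OCC=C)c(C)c1OCc1ccccc1
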